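The isoquinoline benzo ring is opened at C5–C6, its only pair of adjacent unsubstituted CH carbons. This ring can then be closed by olefin metathesis on a finished pyridine whose two methyl groups (later C1-Me and C3-Me) shield N2 from ruthenium. In one operation the metathesis joins a pyridine 4-vinyl group to an allylic vinyl group. It gives a 7,8-dihydroisoquinolin-8-ol that already bears the naphthyl group on sp3 C7. The hindered C7–C1' biaryl axis appears only afterwards, when the carbinol is oxidised and the ketone aromatises. The precursor is a 1-(4-vinylpyridin-3-yl)-2-naphthylbut-3-en-1-ol, assembled by allylboration of a 4-vinylnicotinaldehyde with a gamma-naphthyl allylboronate.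

Key step: step 12

Assumption: the target SMILES defines no configuration at the C7–C1' axis and holds no stereocentre, so the racemic atropisomer mixture is made.

Step 1
Reactants: 1 ethyl 4-hydroxy-2,6-dimethylpyridine-3-carboxylate
Product: 2 ethyl 4-chloro-2,6-dimethylpyridine-3-carboxylate
Conditions: POCl3 (neat), 100 °C; ice, aq Na2CO3
Reagents that add atoms: phosphoryl chloride, O=P(Cl)(Cl)Cl
Why: Deoxychlorination of a 4-hydroxypyridine/4-pyridone by addition–elimination through its O-dichlorophosphate is the standard entry to 4-chloropyridines and leaves the ester untouched.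

Step 2
Reactants: 2 ethyl 4-chloro-2,6-dimethylpyridine-3-carboxylate
Product: 3 (4-chloro-2,6-dimethylpyridin-3-yl)methanol
Conditions: i-Bu2AlH (2.5 equiv), CH2Cl2, −78 to 0 °C; aq Rochelle salt
Reagents that add atoms: none
Why: Ester reduction by two hydride transfers from i-Bu2AlH should proceed at low temperature, where neither the C–Cl bond nor the pyridine ring is attacked.

Step 3
Reactants: 3 (4-chloro-2,6-dimethylpyridin-3-yl)methanol
Product: 4 4-chloro-2,6-dimethylpyridine-3-carbaldehyde
Conditions: activated MnO2 (10 equiv), CH2Cl2, rt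
Reagents that add atoms: none
Why: Heterogeneous MnO2 oxidation of a benzylic-type pyridylmethanol stops at the aldehyde under neutral conditions.

Step 4
Reactants: 4 4-chloro-2,6-dimethylpyridine-3-carbaldehyde; 5 2-ethenyl-4,4,5,5-tetramethyl-1,3,2-dioxaborolane
Product: 6 4-ethenyl-2,6-dimethylpyridine-3-carbaldehyde
Conditions: PdCl2(dppf) (3 mol %), K2CO3, 1,4-dioxane/H2O, BHT (trace), 80 °C
Reagents that add atoms: none
Why: Suzuki–Miyaura vinylation should be easy because the C4–Cl bond is activated by the ring nitrogen and the ortho formyl group, and placing it last in this branch means only one polymerisable vinylpyridine has to be handled.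

Step 5
Reactants: 7 N,N-diethyl-2-methoxybenzamide; 8 3-bromo-2-methylprop-1-ene
Product: 11 N,N-diethyl-2-methoxy-6-(2-methylprop-2-en-1-yl)benzamide, via aryllithium 9 (not isolated), via arylmagnesium bromide 10 (not isolated)
Conditions: s-BuLi, TMEDA, THF, −78 °C; MgBr2·OEt2, −78 to 0 °C; 8, 0 °C to rt
Reagents that add atoms: none
Why: In this directed ortho-metalation the diethylamide, the stronger director, steers s-BuLi to C6, and transmetalation to magnesium lowers the basicity so that the allylic bromide is substituted cleanly.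

Step 6
Reactants: 11 N,N-diethyl-2-methoxy-6-(2-methylprop-2-en-1-yl)benzamide
Product: 14 8-methoxy-3-methylnaphthalen-1-ol, via 2H-naphthalen-1-one 12 (not isolated), via lithium naphtholate 13 (not isolated)
Conditions: LiN(iPr)2 (2.2 equiv), THF, −78 °C to rt; 1 M HCl
Reagents that add atoms: none
Why: This is the anionic benzannulation of an ortho-allylbenzamide, in which deprotonation of the benzylic allylic CH2, attack of the allyl anion terminus on the amide carbonyl (six-membered closure), loss of LiNEt2 and enolisation give the 1-naphthol with the methyl group fixed at C3.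

Step 7
Reactants: 14 8-methoxy-3-methylnaphthalen-1-ol
Product: 15 1,8-dimethoxy-3-methylnaphthalene
Conditions: MeI, K2CO3, DMF, 40 °C
Reagents that add atoms: iodomethane, CI
Why: Williamson etherification of the naphtholate is routine even for peri-hydrogen-bonded 8-methoxy-1-naphthols.

Step 8
Reactants: 15 1,8-dimethoxy-3-methylnaphthalene
Product: 16 1-bromo-4,5-dimethoxy-2-methylnaphthalene
Conditions: NBS (1.0 equiv), MeCN, 0 °C, dark
Reagents that add atoms: N-bromosuccinimide, O=C1CCC(=O)N1Br
Why: Electrophilic aromatic bromination should go para to a methoxy group at the one such position that the ortho methyl group activates further, while the polar solvent, darkness and low temperature suppress radical benzylic bromination.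

Step 9
Reactants: 16 1-bromo-4,5-dimethoxy-2-methylnaphthalene; 17 acrolein
Product: 20 1-(4,5-dimethoxy-2-methylnaphthalen-1-yl)prop-2-en-1-yl acetate (racemic), via naphthyllithium 18 (not isolated), via lithium alkoxide 19 (not isolated)
Conditions: n-BuLi, THF, −78 °C; 17, −78 °C; Ac2O, −78 to 0 °C
Reagents that add atoms: acetic anhydride, CC(=O)OC(C)=O
Why: Bromine–lithium exchange, 1,2-addition of the aryllithium to the enal and acetylation of the alkoxide in the flask are all standard, and the new carbinol centre forms without control (racemic) and is erased in step 10.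

Step 10
Reactants: 20 1-(4,5-dimethoxy-2-methylnaphthalen-1-yl)prop-2-en-1-yl acetate
Product: 21 2-[(E)-3-(4,5-dimethoxy-2-methylnaphthalen-1-yl)prop-2-en-1-yl]-4,4,5,5-tetramethyl-1,3,2-dioxaborolane
Conditions: B2pin2 (1.1 equiv), Pd2(dba)3 (2.5 mol %, zerovalent palladium), DMSO, 50 °C
Reagents that add atoms: bis(pinacolato)diboron, CC1(C)OB(OC1(C)C)B1OC(C)(C)C(C)(C)O1
Why: In this palladium-catalysed allylic borylation the eta-3-allylpalladium acetate transmetalates with B2pin2 and eliminates reductively at the unhindered terminus, so the linear E-boronate should result even if 20 has partly rearranged to its linear allylic isomer.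

Step 11
Reactants: 6 4-ethenyl-2,6-dimethylpyridine-3-carbaldehyde; 21 2-[(E)-3-(4,5-dimethoxy-2-methylnaphthalen-1-yl)prop-2-en-1-yl]-4,4,5,5-tetramethyl-1,3,2-dioxaborolane
Product: 23 1-(4-ethenyl-2,6-dimethylpyridin-3-yl)-2-(4,5-dimethoxy-2-methylnaphthalen-1-yl)but-3-en-1-ol (racemic; mainly anti expected), via pinacol borate ester 22 (not isolated)
Conditions: toluene (1 M), BHT (1 mol %), 60 °C; then H2O
Reagents that add atoms: none
Why: Uncatalysed allylboration through a closed Zimmerman–Traxler chair forms the C7–C8 bond at the gamma carbon only, and the E-boronate should set the two new centres anti (racemic), which does not matter because both are erased in step 13.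

Step 12
Reactants: 23 1-(4-ethenyl-2,6-dimethylpyridin-3-yl)-2-(4,5-dimethoxy-2-methylnaphthalen-1-yl)but-3-en-1-ol
Product: 24 7-(4,5-dimethoxy-2-methylnaphthalen-1-yl)-1,3-dimethyl-7,8-dihydroisoquinolin-8-ol (racemic; cis expected from anti-23)
Conditions: RuCl2(=CHPh)(H2IMes)(PCy3) (second-generation Grubbs catalyst, 5 mol %), 1,4-benzoquinone (10 mol %), CH2Cl2 (0.005 M), argon sparge, 40 °C; Et3N-deactivated silica
Reagents that add atoms: none
Why: By the Chauvin mechanism the catalyst should trade its benzylidene preferentially for the non-conjugated allylic vinyl group, the alkylidene now on C6 adds across the pyridine 4-vinyl group, and collapse of the ruthenacyclobutane leaves C5=C6 and a methylidene that carries the chain while ethene escapes. The closest known reaction type is ring-closing metathesis of 1-(2-vinylaryl)but-3-en-1-ols to 1,2-dihydronaphthalen-1-ols, which has also been run on vinylpyridines. The one ring closed is the six-membered carbocycle C4a–C5–C6–C7–C8–C8a, made from a 1,7-diene in which the pyridine C3–C4 bond holds two tether atoms cis. No stereocentre is created and C7 and C8 are not touched, so the relative configuration of 23 is simply carried over. The step needs cyclisation to win over nitrogen binding, dimerisation and double-bond migration: the methyl groups on both sides of N2 block coordination, high dilution and the preorganised tether favour closure, and benzoquinone intercepts ruthenium hydrides. Mild temperature and acid-free isolation keep the product, an arene hydrate, from aromatising by loss of water.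

Step 13
Reactants: 24 7-(4,5-dimethoxy-2-methylnaphthalen-1-yl)-1,3-dimethyl-7,8-dihydroisoquinolin-8-ol
Product: 26 7-(4,5-dimethoxy-2-methylnaphthalen-1-yl)-1,3-dimethylisoquinolin-8-ol (racemic axis), via 7H-isoquinolin-8-one 25 (not isolated)
Conditions: Dess–Martin periodinane (1.1 equiv), NaHCO3 (5 equiv), CH2Cl2, 0 °C to rt; then Et3N (0.2 equiv)
Reagents that add atoms: none
Why: Bicarbonate-buffered Dess–Martin oxidation avoids the acid that would dehydrate the carbinol, and ketone 25, whose C7–H is alpha to the carbonyl, allylic and benzylic, should enolise at once to the aromatic phenol, erasing both stereocentres and creating the biaryl axis as a racemate.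

Step 14
Reactants: 26 7-(4,5-dimethoxy-2-methylnaphthalen-1-yl)-1,3-dimethylisoquinolin-8-ol
Product: 27 7-(4,5-dimethoxy-2-methylnaphthalen-1-yl)-8-methoxy-1,3-dimethylisoquinoline (target)
Conditions: Cs2CO3, MeI (1.1 equiv), DMF, rt
Reagents that add atoms: iodomethane, CI
Why: Williamson O-methylation of the caesium phenoxide keeps the aromatic isoquinoline intact, and the nitrogen, flanked by two methyl groups, should be too hindered to be quaternised by a near-stoichiometric amount of MeI at room temperature.

Compound list
1 | ethyl 4-hydroxy-2,6-dimethylpyridine-3-carboxylate | CCOC(=O)c1c(O)cc(C)nc1C | starting material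
2 | ethyl 4-chloro-2,6-dimethylpyridine-3-carboxylate | CCOC(=O)c1c(Cl)cc(C)nc1C | intermediate
3 | (4-chloro-2,6-dimethylpyridin-3-yl)methanol | OCc1c(Cl)cc(C)nc1C | intermediate
4 | 4-chloro-2,6-dimethylpyridine-3-carbaldehyde | O=Cc1c(Cl)cc(C)nc1C | intermediate
5 | 2-ethenyl-4,4,5,5-tetramethyl-1,3,2-dioxaborolane | C=CB1OC(C)(C)C(C)(C)O1 | starting material
6 | 4-ethenyl-2,6-dimethylpyridine-3-carbaldehyde | C=Cc1cc(C)nc(C)c1C=O | intermediate
7 | N,N-diethyl-2-methoxybenzamide | CCN(CC)C(=O)c1ccccc1OC | starting material
8 | 3-bromo-2-methylprop-1-ene | C=C(C)CBr | starting material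
9 | [2-(diethylcarbamoyl)-3-methoxyphenyl]lithium (not isolated) | CCN(CC)C(=O)c1c([Li])cccc1OC | intermediate
10 | [2-(diethylcarbamoyl)-3-methoxyphenyl]magnesium bromide (not isolated) | CCN(CC)C(=O)c1c([Mg]Br)cccc1OC | intermediate
11 | N,N-diethyl-2-methoxy-6-(2-methylprop-2-en-1-yl)benzamide | CCN(CC)C(=O)c1c(CC(C)=C)cccc1OC | intermediate
12 | 8-methoxy-3-methylnaphthalen-1(2H)-one (not isolated) | COc1cccc2C=C(C)CC(=O)c12 | intermediate
13 | lithium 8-methoxy-3-methylnaphthalen-1-olate (not isolated) | COc1cccc2cc(C)cc(O[Li])c12 | intermediate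
14 | 8-methoxy-3-methylnaphthalen-1-ol | COc1cccc2cc(C)cc(O)c12 | intermediate
15 | 1,8-dimethoxy-3-methylnaphthalene | COc1cccc2cc(C)cc(OC)c12 | intermediate
16 | 1-bromo-4,5-dimethoxy-2-methylnaphthalene | COc1cccc2c(Br)c(C)cc(OC)c12 | intermediate
17 | acrolein (prop-2-enal) | C=CC=O | starting material
18 | (4,5-dimethoxy-2-methylnaphthalen-1-yl)lithium (not isolated) | COc1cccc2c([Li])c(C)cc(OC)c12 | intermediate
19 | lithium 1-(4,5-dimethoxy-2-methylnaphthalen-1-yl)prop-2-en-1-olate, racemic (not isolated) | C=CC(O[Li])c1c(C)cc(OC)c2c(OC)cccc12 | intermediate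
20 | 1-(4,5-dimethoxy-2-methylnaphthalen-1-yl)prop-2-en-1-yl acetate, racemic | C=CC(OC(C)=O)c1c(C)cc(OC)c2c(OC)cccc12 | intermediate
21 | 2-[(E)-3-(4,5-dimethoxy-2-methylnaphthalen-1-yl)prop-2-en-1-yl]-4,4,5,5-tetramethyl-1,3,2-dioxaborolane | COc1cccc2c(/C=C/CB3OC(C)(C)C(C)(C)O3)c(C)cc(OC)c12 | intermediate
22 | O-(4,4,5,5-tetramethyl-1,3,2-dioxaborolan-2-yl) ether of 23, racemic (not isolated) | C=CC(C(OB1OC(C)(C)C(C)(C)O1)c1c(C)nc(C)cc1C=C)c1c(C)cc(OC)c2c(OC)cccc12 | intermediate
23 | 1-(4-ethenyl-2,6-dimethylpyridin-3-yl)-2-(4,5-dimethoxy-2-methylnaphthalen-1-yl)but-3-en-1-ol, racemic, anti isomer expected to dominate (OH and naphthyl on opposite faces of the zigzag pyridyl–C1–C2–vinyl chain); drawn flat because both centres are erased later | C=CC(C(O)c1c(C)nc(C)cc1C=C)c1c(C)cc(OC)c2c(OC)cccc12 | intermediate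
24 | 7-(4,5-dimethoxy-2-methylnaphthalen-1-yl)-1,3-dimethyl-7,8-dihydroisoquinolin-8-ol, racemic, cis expected from anti-23; drawn flat | Cc1cc2c(c(C)n1)C(O)C(c1c(C)cc(OC)c3c(OC)cccc13)C=C2 | intermediate
25 | 7-(4,5-dimethoxy-2-methylnaphthalen-1-yl)-1,3-dimethylisoquinolin-8(7H)-one, racemic (not isolated) | Cc1cc2c(c(C)n1)C(=O)C(c1c(C)cc(OC)c3c(OC)cccc13)C=C2 | intermediate
26 | 7-(4,5-dimethoxy-2-methylnaphthalen-1-yl)-1,3-dimethylisoquinolin-8-ol, racemic axis | Cc1cc2ccc(-c3c(C)cc(OC)c4c(OC)cccc34)c(O)c2c(C)n1 | intermediate
27 | 7-(4,5-dimethoxy-2-methylnaphthalen-1-yl)-8-methoxy-1,3-dimethylisoquinoline, racemic axis | COc1c(-c2c(C)cc(OC)c3c(OC)cccc23)ccc2cc(C)nc(C)c12 | target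

Total step count: 14. Longest linear sequence: 10 (steps 5–14). The pyridine branch (steps 1–4) joins at step 11.

Steps most likely to fail

Step 11. Bond formation between two carbons that each carry a doubly ortho-flanked aryl group may be so slow that thermal polymerisation of the vinylpyridine or protodeboronation overtakes the addition. The fallback sets out from acetate 20 and aldehyde 6 and replaces the boronate by a much more nucleophilic allylmetal made by umpolung. With Pd(PPh3)4 (catalytic, zerovalent palladium) and InI (monovalent indium) in THF at room temperature, reductive transmetalation of the eta-3-allylpalladium acetate gives (E)-3-(4,5-dimethoxy-2-methylnaphthalen-1-yl)prop-2-en-1-ylindium acetate iodide F1. F1 should add to 6 through its gamma carbon without heating. Aqueous work-up comes back to the route at 23, and step 10 is bypassed.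

Step 12. Catalyst deactivation by the basic substrate or by chelation of the free hydroxyl group may stall the closure. Migration of the allylic double bond, or loss of water from the product during a long reaction, may divert material. The fallback sets out from 23 and moves the oxidation in front of the ring closure. Buffered Dess–Martin oxidation gives 1-(4-ethenyl-2,6-dimethylpyridin-3-yl)-2-(4,5-dimethoxy-2-methylnaphthalen-1-yl)but-3-en-1-one F2. F2 is closed with RuCl2(H2IMes)(=CH-C6H4-2-OiPr), the second-generation Hoveyda–Grubbs catalyst, in toluene at 60 °C. The metathesis product is 25, which aromatises in the flask, so the closure becomes irreversible and no dehydration-prone carbinol is ever formed. The route is rejoined at 26.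

Step 13. Elimination of water through the activated C8–O intermediate, driven by aromatisation, may compete with hydrogen removal at C8, and the liberated phenol may be oxidised further. The fallback sets out from 24 and removes the driving force for elimination first.
- Hydrogenation (H2, Pd/C, EtOAc) gives 7-(4,5-dimethoxy-2-methylnaphthalen-1-yl)-1,3-dimethyl-5,6,7,8-tetrahydroisoquinolin-8-ol F3.
- Dess–Martin oxidation gives 7-(4,5-dimethoxy-2-methylnaphthalen-1-yl)-1,3-dimethyl-6,7-dihydro-5H-isoquinolin-8-one F4.
- KN(SiMe3)2 and Me3SiCl in THF at −78 °C give 7-(4,5-dimethoxy-2-methylnaphthalen-1-yl)-1,3-dimethyl-8-(trimethylsilyloxy)-5,6-dihydroisoquinoline F5.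
- Saegusa–Ito dehydrogenation with Pd(OAc)2 (divalent palladium) in MeCN gives 7-(4,5-dimethoxy-2-methylnaphthalen-1-yl)-1,3-dimethylisoquinolin-8(5H)-one F6, which tautomerises, so the route is rejoined at 26.

Further compounds
F1 | step 11 | (E)-3-(4,5-dimethoxy-2-methylnaphthalen-1-yl)prop-2-en-1-ylindium acetate iodide | COc1cccc2c(/C=C/C[In](I)OC(C)=O)c(C)cc(OC)c12
F2 | step 12 | 1-(4-ethenyl-2,6-dimethylpyridin-3-yl)-2-(4,5-dimethoxy-2-methylnaphthalen-1-yl)but-3-en-1-one (racemic) | C=CC(C(=O)c1c(C)nc(C)cc1C=C)c1c(C)cc(OC)c2c(OC)cccc12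
F3 | step 13 | 7-(4,5-dimethoxy-2-methylnaphthalen-1-yl)-1,3-dimethyl-5,6,7,8-tetrahydroisoquinolin-8-ol (racemic) | Cc1cc2c(c(C)n1)C(O)C(c1c(C)cc(OC)c3c(OC)cccc13)CC2
F4 | step 13 | 7-(4,5-dimethoxy-2-methylnaphthalen-1-yl)-1,3-dimethyl-6,7-dihydro-5H-isoquinolin-8-one (racemic) | Cc1cc2c(c(C)n1)C(=O)C(c1c(C)cc(OC)c3c(OC)cccc13)CC2
F5 | step 13 | 7-(4,5-dimethoxy-2-methylnaphthalen-1-yl)-1,3-dimethyl-8-(trimethylsilyloxy)-5,6-dihydroisoquinoline | Cc1cc2c(c(C)n1)C(O[Si](C)(C)C)=C(c1c(C)cc(OC)c3c(OC)cccc13)CC2
F6 | step 13 | 7-(4,5-dimethoxy-2-methylnaphthalen-1-yl)-1,3-dimethylisoquinolin-8(5H)-one | Cc1cc2c(c(C)n1)C(=O)C(c1c(C)cc(OC)c3c(OC)cccc13)=CC2
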